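The rate constants belong to no real substance, and the outcome is calculated.

Start with one ratio.

| setting | alder | ash | birch | larch |
|---|---|---|---|---|
| starting material | 20 mM | 20 mM | 20 mM | 20 mM |
| coupling partner | 26.0 mM | 26.0 mM | 26.0 mM | 26.0 mM |
| second substrate | 4.00 mM | 4.00 mM | 4.00 mM | 4.00 mM |
| protic impurity | 6.00 mM | 6.00 mM | 6.00 mM | 6.00 mM |
| temperature | 70 °C |  | 85 °C | 55 °C |
| time | 5.0 min | 5.0 min | 5.0 min | 5.0 min |
| remark |  | at 85 °C until 1.5 min, from then on at 55 °C |  |  |

1. the flask with the highest share of target in all that became target or over-reaction product ("all alike" if they lie within 1.5 percentage points) (alder / ash / birch / larch / all alike)
2. share of target in all that became target or over-reaction product, alder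
3. share of target in all that became target or over-reaction product, ash
4. share of target in all that became target or over-reaction product, birch
5. share of target in all that became target or over-reaction product, larch

- in percentages every species weighs as the starting material in it: one self-condensation product counts as two
- a step written with two of one species runs at k times the square of its concentration and takes two of it each time
- at 70 °C the constants are as listed, elsewhere as the activation energies make them

    second substrate + coupling partner → second product (k1 = 0.0180 L mol⁻¹ s⁻¹, Ea1 = 79.0 kJ mol⁻¹)
    starting material + coupling partner → target (k2 = 0.0555 L mol⁻¹ s⁻¹, Ea2 = 73.0 kJ mol⁻¹)
    2 starting material → self-condensation product (k3 = 5.32 × 10⁻⁴ L mol⁻¹ s⁻¹, Ea3 = 61.0 kJ mol⁻¹)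
    second substrate + protic impurity → quenched substrate (k4 = 0.116 L mol⁻¹ s⁻¹, Ea4 = 57.0 kJ mol⁻¹)
    coupling partner + target → over-reaction product (k5 = 0.370 L mol⁻¹ s⁻¹, Ea5 = 74.0 kJ mol⁻¹)
    (constants at 70 °C)

Two colleagues argue at the board. Target is made by one step and used up by another, and both take coupling partner, so dividing the balance of target by that of starting material cancels it. What remains is the selectivity factor S, the rate constant of over-reaction over that of target formation at the flask's temperature, 6.77 in birch. If x is the fraction of starting material left and self-condensation is set aside, target as a fraction of the charge is (x − x^S)/(S − 1), and the share asked for is that divided by 1 − x.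

The first colleague looks at S. It is 6.67 in alder and 6.56 in larch; the two activation energies differ by 1.00 kJ mol⁻¹. With starting material half gone, the formula gives 17.0% for birch and 17.6% for larch, which lie within the margin. So she expects the flasks to lie together.

The second colleague looks at x, since target formation speeds up by a factor of 9.4 from larch to birch.

My own reckoning follows the second and needs a balance. Over-reaction has the larger rate constant, so as an estimate I charge 2 coupling partner for each starting material lost. On that count coupling partner is the limiting reagent. With A the concentration of starting material and r the starting-material charge less half the coupling-partner charge, 7.00 mM, coupling partner left is 2(A − r). Then (A − r)/A decays exponentially with rate constant 2rk, where k is the constant of target formation.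

This leaves x of 72.1% in alder, 70.5% in ash, 52.2% in birch and 88.5% in larch. Taking ash at the S of alder, my shares are 38.5% for alder, 36.4% for ash, 18.5% for birch and 68.3% for larch.

The forecast is the second colleague's number: 36.5% for alder, 34.5% for ash, 17% for birch and 67% for larch, with larch on top, since “the share depends almost entirely on how far each flask has been driven”. Each of my shares stands above the forecast's, but the order is the same.

The simulation gives 36.6% for alder, 34.4% for ash, 17.1% for birch and 67.4% for larch, the highest being larch. The forecast holds. Alder and ash lie 2.2 percentage points apart, against a margin of 1.5 points.

The length of the run carried the weight: larch gives 67.4% at the asked time, and with the short run taken away, left ten times as long, it gives 16.8%. Its starting material then stands at 48.1%, beside the 49.7% of birch at the asked time, and the shares, 16.8% and 17.1%, lie together. So the first colleague's view holds for these two readings, larch late and birch at the asked time, with nearly equal starting material left. With that reading of x, S gives birch 16.8%.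

The neighbour of birch charged with 10 mM of coupling partner has the same S, and with 76% of its starting material left the formula gives 43.0%. The simulation of that neighbour gives 44.4%.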